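**Plan**

- Retrosynthetic cuts: (a) the ester bond between the acrylic acid of half A and the C12' oxygen of half B, which gives two monomers of opposite handedness; (b) in each monomer the ε-lactone at C8=C9 (ring-closing metathesis) and O–C7 (carboxylate alkylation); (c) the isopropyl carbon and C12 rejoined as a C(Me)=CH bridge (ozonolysis); (d) C4–C5 and C1–C10 (Diels–Alder).
- Forward order: ring A arises first, as one ring of a bicyclo[2.2.2]octene. Ozonolysis unzips the bridge, a cis γ-lactone (C6–O–C12) stores C6 and C12 while acetyl and C9 become isopropenyl and vinyl, metathesis closes the ε-lactone, and the two monomers are joined by esterification.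
- Enabling feature: in ring A (C1–C2–C3–C4–C5–C10) the isopropyl carbon on C1 and C12 on C4 are 1,4-related and on the same face, like the two ends of a cut two-carbon bridge. C5 (bearing C6) and C10 (bearing C9) lie between them and are trans, like the two carbons of an E-dienophile.
- Stereochemistry: all four stereocentres of each half come from one endo Diels–Alder step under imidazolidinone catalysis, with the (5R)-catalyst for the acid half (A series) and the (5S)-catalyst for the alcohol half (B series). No later step creates or inverts a stereocentre.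

Key step: step 2

**Remarks on the chemistry**

- Locants refer to one monomer: ring A = C1–C2–C3–C4–C5–C10; C6 = lactone carbonyl; C7 = OCH2; C8 = acrylate α-carbon; C9 = vinylic CH; C12 = CH2O on C4. Primed locants belong to half B.
- "A-series configuration" means: with ring A drawn C1→C2→C3→C4→C5→C10 clockwise, the C1 substituent, C12 and C6 point up, and the C4 oxygen and C9 point down. The B series is the mirror image.
- The sense of induction is assumed from the usual face selectivity of this catalyst class (the (5S)-catalyst lets the diene add to the α-Si face of the iminium ion). If the first adduct proved antipodal, the two catalyst enantiomers would exchange roles.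
- (E)-4,4-Dimethoxybut-2-enal (fumaraldehyde mono(dimethyl acetal)) is taken as commercial.
- Steps 12–20 repeat steps 2–10 on the enantiomers.

**Route**

Step 1
Reactants: 1 3-methylcyclohex-2-en-1-one; 2 chlorotriethylsilane
Product: 4 silyl dienol ether, via bromomagnesium dienolate 3 (not isolated)
Conditions: MeMgBr (1.1 equiv.), FeCl3 (5 mol %), Et2O, −20 °C; then Et3SiCl, Et3N, DMPU, −20 °C → rt
Reagents that add atoms: chlorotriethylsilane, CC[Si](CC)(CC)Cl
Why: Kharasch-type iron-catalysed deprotonation with MeMgBr should give the thermodynamic, fully conjugated endocyclic dienolate (γ-deprotonation at the ring CH2) without carbonyl addition, and O-silylation of this magnesium dienolate (silyl enol ether formation) delivers the 1-silyloxy-1,3-diene; no stereocentre is formed.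

Step 2
Reactants: 4 silyl dienol ether; 5 (E)-4,4-dimethoxybut-2-enal
Product: 6 adduct A
Conditions: (5R)-5-benzyl-2,2,3-trimethylimidazolidin-4-one hydrochloride (20 mol %), 4 (1.5 equiv.), MeCN/H2O (95:5), −20 °C
Reagents that add atoms: water (oxygen of the formyl group after iminium hydrolysis), O
Why: The amine salt condenses with enal 5 to an (E)-configured α,β-unsaturated iminium ion whose lowered LUMO undergoes a concerted but asynchronous [4+2] cycloaddition with the electron-rich diene 4, and hydrolysis of the product iminium returns the catalyst; the closest known reaction type is the imidazolidinone-catalysed Diels–Alder reaction of enals with cyclohexa-1,3-dienes. Ring A (C1–C2–C3–C4–C5–C10) closes in a suprafacial six-membered [4π+2π] mode by forming C4–C5 and C1–C10 together, which leaves it as one ring of the bicyclo[2.2.2]octene with the C(Me)=CH unit as a two-carbon bridge over C1 and C4. C5 and C10 are trans because the E geometry of the dienophile is retained, C1 and C4 follow from the endo transition state that places the iminium carbon (later C6) under the diene and so syn to the alkene bridge, and the absolute sense comes from the benzyl group of the catalyst, which blocks one face of the iminium ion. Regioselectivity is secured by the donor oxygen and the 3-methyl group, which make the unsubstituted diene terminus (later C1) the most nucleophilic so that it bonds to the β-carbon (later C10); endo selectivity is secured by secondary overlap of the iminium π-system and by the absence of any π-substituent on the acetal carbon; enantioselectivity is secured by the catalyst, the (5R)-enantiomer being expected to give the A series.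

Step 3
Reactants: 6 adduct A
Product: 7 acid A
Conditions: NaClO2, NaH2PO4, 2-methyl-2-butene, t-BuOH/H2O, 0 °C
Reagents that add atoms: sodium chlorite, [Na+].[O-]Cl=O
Why: Pinnick (chlorite) oxidation converts the hindered formyl group into the carboxylic acid under buffered conditions that should leave the tertiary silyl ether, the acetal and, with 2-methyl-2-butene as hypochlorite scavenger, the bridging alkene untouched and should not epimerise C5.

Step 4
Reactants: 7 acid A
Product: 10 γ-lactone acetal A, via keto aldehyde acid A 8 (not isolated), via hydroxy keto acid A 9 (not isolated)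
Conditions: O3, CH2Cl2/MeOH (4:1), −78 °C; Me2S, −78 → 0 °C; NaBH4, −78 → −40 °C; pH 4 work-up, then PPTS (cat.), CH2Cl2, rt
Reagents that add atoms: ozone, [O-][O+]=O
Why: Criegee ozonolysis of the only alkene, the electron-rich trisubstituted bridge, unzips the bicycle into ring A with cis-1,4 acetyl (on C1) and formyl (C12, on C4) groups without touching a stereocentre, NaBH4 at low temperature reduces the aldehyde chemoselectively in the presence of the methyl ketone, and the new C12 hydroxyl, cis to the C5 carboxyl, lactonises, so that the γ-lactone protects both groups at no extra cost.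

Step 5
Reactants: 10 γ-lactone acetal A
Product: 11 keto aldehyde lactone A
Conditions: PPTS (0.2 equiv.), acetone/H2O (10:1), 45 °C
Reagents that add atoms: water, O
Why: Acid-catalysed acetal hydrolysis (transacetalisation to acetone) frees the C9 aldehyde under conditions mild enough for the hindered tertiary triethylsilyl ether and the lactone, and the equatorial, trans configuration at C10 is the thermodynamically preferred one, so enolisation cannot erode it.

Step 6
Reactants: 11 keto aldehyde lactone A; 12 methyltriphenylphosphonium bromide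
Product: 14 diene lactone A, via vinyl ketone A 13 (not isolated)
Conditions: Ph3PCH3Br (4 equiv.), KOt-Bu (3.8 equiv.), THF, 0 °C; add 11 at −78 °C, then → rt
Reagents that add atoms: methyltriphenylphosphonium bromide, C[P+](c1ccccc1)(c1ccccc1)c1ccccc1.[Br-]
Why: Twofold Wittig methylenation turns the aldehyde (at −78 °C, before an aldol reaction with the neighbouring methyl ketone can intervene) into the C10 vinyl group and the methyl ketone (on warming) into the isopropenyl group, the lactone being far less electrophilic towards the ylide; C1 and C10 carry their substituents equatorially and are not at risk.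

Step 7
Reactants: 14 diene lactone A; 15 tert-butylchlorodimethylsilane
Product: 18 silyloxy acid A, via potassium hydroxy carboxylate A 16 (not isolated), via bis-silyl compound A 17 (not isolated)
Conditions: KOH (1.05 equiv.), THF/MeOH/H2O, rt; evaporate; TBSCl (2.5 equiv.), imidazole, DMF, rt; K2CO3 (cat.), MeOH/H2O, rt; pH 5 work-up
Reagents that add atoms: potassium hydroxide, [K+].[OH-]; tert-butylchlorodimethylsilane, CC(C)(C)[Si](C)(C)Cl
Why: Saponification of the γ-lactone, exhaustive silylation of the dry hydroxy carboxylate and selective hydrolysis of the labile silyl ester are the standard way to turn a lactone into a silyloxy acid; once the C12 oxygen is silylated the acid can no longer relactonise, and the nearly neutral salt should keep 1,2-silyl migration from the tertiary oxygen low.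

Step 8
Reactants: 18 silyloxy acid A; 19 tert-butyl 2-(bromomethyl)acrylate
Product: 20 triene ester A
Conditions: Cs2CO3 (1.2 equiv.), 19 (1.3 equiv.), DMF, 0 °C → rt
Reagents that add atoms: tert-butyl 2-(bromomethyl)acrylate, C=C(CBr)C(=O)OC(C)(C)C
Why: O-Alkylation of the caesium carboxylate with the allylic bromide (SN2, or SN2' giving the same product) is insensitive to the hindrance around C6 and installs C7, C8 and the protected carboxyl in one operation; no stereocentre is involved.

Step 9
Reactants: 20 triene ester A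
Product: 21 isopropenyl ε-lactone A
Conditions: second-generation Grubbs catalyst RuCl2(H2IMes)(PCy3)(=CHPh) (10 mol %), toluene (2 mM), 80 °C, argon sparge
Reagents that add atoms: none
Why: Ring-closing metathesis should start at the monosubstituted vinyl group and close onto the 1,1-disubstituted acrylate to give the seven-membered ε-lactone with the C8=C9 alkene, whose geometry is fixed by the ring; precedent is the ring closure of dienes made from 2-(bromomethyl)acrylates, and the isopropenyl group cannot take part because that would need a four- or eight-membered ring with a tetrasubstituted alkene.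

Step 10
Reactants: 21 isopropenyl ε-lactone A
Product: 22 protected monomer A
Conditions: H2 (1 atm), RhCl(PPh3)3 (10 mol %), benzene, rt
Reagents that add atoms: none
Why: Homogeneous hydrogenation with RhCl(PPh3)3 reduces the unhindered 1,1-disubstituted isopropenyl alkene much faster than the trisubstituted, conjugated ring alkene (the selectivity known from carvone) and gives the isopropyl group, whose CH carries two methyl groups and is not a stereocentre.

Step 11
Reactants: 22 protected monomer A
Product: 24 acid partner A, via trimethylsilyl ester A 23 (not isolated)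
Conditions: TMSOTf (2 equiv.), 2,6-lutidine (3 equiv.), CH2Cl2, 0 °C; then pH 5 buffer/MeOH
Reagents that add atoms: none
Why: Silyl triflate-mediated cleavage of the tert-butyl ester (loss of isobutene from the O-silylated ester, then hydrolysis of the trimethylsilyl ester on work-up) is non-protic and should therefore spare the two silyl ethers and the lactone, which a protic acid would not.

Step 12
Reactants: 4 silyl dienol ether; 5 (E)-4,4-dimethoxybut-2-enal
Product: 25 adduct B
Conditions: (5S)-5-benzyl-2,2,3-trimethylimidazolidin-4-one hydrochloride (20 mol %), 4 (1.5 equiv.), MeCN/H2O (95:5), −20 °C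
Reagents that add atoms: water (oxygen of the formyl group after iminium hydrolysis), O
Why: Same iminium-catalysed endo Diels–Alder reaction as in step 2; the (5S)-catalyst shields the opposite face of the iminium ion, so the four stereocentres (C1', C4', C5', C10') should form in the mirror-image sense.

Step 13
Reactants: 25 adduct B
Product: 26 acid B
Conditions: NaClO2, NaH2PO4, 2-methyl-2-butene, t-BuOH/H2O, 0 °C
Reagents that add atoms: sodium chlorite, [Na+].[O-]Cl=O
Why: Pinnick oxidation as in step 3, applied to the enantiomer; no stereocentre is affected.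

Step 14
Reactants: 26 acid B
Product: 29 γ-lactone acetal B, via keto aldehyde acid B 27 (not isolated), via hydroxy keto acid B 28 (not isolated)
Conditions: O3, CH2Cl2/MeOH (4:1), −78 °C; Me2S, −78 → 0 °C; NaBH4, −78 → −40 °C; pH 4 work-up, then PPTS (cat.), CH2Cl2, rt
Reagents that add atoms: ozone, [O-][O+]=O
Why: Criegee ozonolysis, chemoselective aldehyde reduction and γ-lactonisation as in step 4, applied to the enantiomer.

Step 15
Reactants: 29 γ-lactone acetal B
Product: 30 keto aldehyde lactone B
Conditions: PPTS (0.2 equiv.), acetone/H2O (10:1), 45 °C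
Reagents that add atoms: water, O
Why: Acid-catalysed acetal hydrolysis as in step 5, applied to the enantiomer.

Step 16
Reactants: 30 keto aldehyde lactone B; 12 methyltriphenylphosphonium bromide
Product: 32 diene lactone B, via vinyl ketone B 31 (not isolated)
Conditions: Ph3PCH3Br (4 equiv.), KOt-Bu (3.8 equiv.), THF, 0 °C; add 30 at −78 °C, then → rt
Reagents that add atoms: methyltriphenylphosphonium bromide, C[P+](c1ccccc1)(c1ccccc1)c1ccccc1.[Br-]
Why: Twofold Wittig methylenation as in step 6, applied to the enantiomer.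

Step 17
Reactants: 32 diene lactone B; 15 tert-butylchlorodimethylsilane
Product: 35 silyloxy acid B, via potassium hydroxy carboxylate B 33 (not isolated), via bis-silyl compound B 34 (not isolated)
Conditions: KOH (1.05 equiv.), THF/MeOH/H2O, rt; evaporate; TBSCl (2.5 equiv.), imidazole, DMF, rt; K2CO3 (cat.), MeOH/H2O, rt; pH 5 work-up
Reagents that add atoms: potassium hydroxide, [K+].[OH-]; tert-butylchlorodimethylsilane, CC(C)(C)[Si](C)(C)Cl
Why: Lactone saponification, bis-silylation and silyl ester hydrolysis as in step 7, applied to the enantiomer.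

Step 18
Reactants: 35 silyloxy acid B; 19 tert-butyl 2-(bromomethyl)acrylate
Product: 36 triene ester B
Conditions: Cs2CO3 (1.2 equiv.), 19 (1.3 equiv.), DMF, 0 °C → rt
Reagents that add atoms: tert-butyl 2-(bromomethyl)acrylate, C=C(CBr)C(=O)OC(C)(C)C
Why: Carboxylate O-alkylation as in step 8, applied to the enantiomer.

Step 19
Reactants: 36 triene ester B
Product: 37 isopropenyl ε-lactone B
Conditions: second-generation Grubbs catalyst RuCl2(H2IMes)(PCy3)(=CHPh) (10 mol %), toluene (2 mM), 80 °C, argon sparge
Reagents that add atoms: none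
Why: Ring-closing metathesis as in step 9, applied to the enantiomer.

Step 20
Reactants: 37 isopropenyl ε-lactone B
Product: 38 protected monomer B
Conditions: H2 (1 atm), RhCl(PPh3)3 (10 mol %), benzene, rt
Reagents that add atoms: none
Why: Chemoselective homogeneous hydrogenation of the isopropenyl group as in step 10, applied to the enantiomer.

Step 21
Reactants: 38 protected monomer B
Product: 39 diol partner B
Conditions: HF·pyridine, pyridine, THF, 0 °C → rt
Reagents that add atoms: none
Why: Fluoride-mediated desilylation with pyridine-buffered HF·pyridine removes the primary tert-butyldimethylsilyl and the tertiary triethylsilyl ether while the tert-butyl ester and the lactone survive, and the weakly acidic buffer disfavours attack of the freed C12' hydroxyl on the lactone carbonyl.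

Step 22
Reactants: 24 acid partner A; 39 diol partner B
Product: 41 protected dimer, via mixed anhydride 40 (not isolated)
Conditions: 2,4,6-trichlorobenzoyl chloride, Et3N, THF, rt; then 39, DMAP, toluene, rt
Reagents that add atoms: none
Why: Yamaguchi esterification: DMAP attacks the mixed anhydride at the less hindered acyl group and the resulting acylpyridinium ion acylates the primary C12' hydroxyl of 39 selectively over its tertiary hydroxyl; 24 has no free hydroxyl and 39 no free acid, so only the cross-ester can form and no stereocentre is touched.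

Step 23
Reactants: 41 protected dimer
Product: 43 CNP0340505.1, via persilylated acid 42 (not isolated)
Conditions: TMSOTf (4 equiv.), 2,6-lutidine (6 equiv.), CH2Cl2, 0 °C; then HF·pyridine, pyridine, THF, 0 °C → rt
Reagents that add atoms: none
Why: Two-stage global deprotection: the silyl triflate cleaves the tert-butyl ester as in step 11 (silylating the free tertiary hydroxyl on the way), then buffered HF·pyridine removes all silyl groups, so that the C12 hydroxyl of half A, which could attack the neighbouring lactone, is set free last and only under mild, weakly acidic conditions.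

**Compound list**

1 | 3-methylcyclohex-2-en-1-one | CC1=CC(=O)CCC1 | starting material
2 | chlorotriethylsilane | CC[Si](CC)(CC)Cl | starting material
3 | bromomagnesium 3-methylcyclohexa-1,3-dien-1-olate (linear dienolate) | CC1=CCCC(O[Mg]Br)=C1 | intermediate
4 | silyl dienol ether, triethyl[(3-methylcyclohexa-1,3-dien-1-yl)oxy]silane | CC[Si](CC)(CC)OC1=CC(C)=CCC1 | intermediate
5 | (E)-4,4-dimethoxybut-2-enal | COC(OC)/C=C/C=O | starting material
6 | adduct A, (1R,2S,3R,4S)-3-(dimethoxymethyl)-5-methyl-1-(triethylsilyloxy)bicyclo[2.2.2]oct-5-ene-2-carbaldehyde (formyl endo, syn to C5=C6; acetal exo) | CC[Si](CC)(CC)O[C@]12CC[C@H](C(C)=C1)[C@@H](C(OC)OC)[C@@H]2C=O | intermediate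
7 | acid A, (1R,2S,3R,4S)-3-(dimethoxymethyl)-5-methyl-1-(triethylsilyloxy)bicyclo[2.2.2]oct-5-ene-2-carboxylic acid | CC[Si](CC)(CC)O[C@]12CC[C@H](C(C)=C1)[C@@H](C(OC)OC)[C@@H]2C(=O)O | intermediate
8 | keto aldehyde acid A: ring A with C1 acetyl, C4 formyl and OSiEt3, C5 CO2H, C10 CH(OMe)2; A-series configuration | CC[Si](CC)(CC)O[C@@]1(C=O)CC[C@H](C(C)=O)[C@@H](C(OC)OC)[C@@H]1C(=O)O | intermediate
9 | hydroxy keto acid A: as 8 with C4 CH2OH (C12) | CC[Si](CC)(CC)O[C@@]1(CO)CC[C@H](C(C)=O)[C@@H](C(OC)OC)[C@@H]1C(=O)O | intermediate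
10 | γ-lactone acetal A: cis-fused C6(=O)–O–C12 lactone across C5/C4, C1 acetyl, C10 CH(OMe)2, C4 OSiEt3 | CC[Si](CC)(CC)O[C@@]12CC[C@H](C(C)=O)[C@@H](C(OC)OC)[C@@H]1C(=O)OC2 | intermediate
11 | keto aldehyde lactone A: as 10 with C10 CHO (C9) | CC[Si](CC)(CC)O[C@@]12CC[C@H](C(C)=O)[C@@H](C=O)[C@@H]1C(=O)OC2 | intermediate
12 | methyltriphenylphosphonium bromide | C[P+](c1ccccc1)(c1ccccc1)c1ccccc1.[Br-] | starting material
13 | vinyl ketone A: as 11 with C10 vinyl | CC[Si](CC)(CC)O[C@@]12CC[C@H](C(C)=O)[C@@H](C=C)[C@@H]1C(=O)OC2 | intermediate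
14 | diene lactone A: γ-lactone with C1 isopropenyl and C10 vinyl | CC[Si](CC)(CC)O[C@@]12CC[C@H](C(C)=C)[C@@H](C=C)[C@@H]1C(=O)OC2 | intermediate
15 | tert-butylchlorodimethylsilane | CC(C)(C)[Si](C)(C)Cl | starting material
16 | potassium hydroxy carboxylate A: ring-opened 14, C12 OH, C5 CO2K | CC[Si](CC)(CC)O[C@@]1(CO)CC[C@H](C(C)=C)[C@@H](C=C)[C@@H]1C(=O)[O-].[K+] | intermediate
17 | bis-silyl compound A: C12 OTBS, C5 CO2TBS | CC[Si](CC)(CC)O[C@@]1(CO[Si](C)(C)C(C)(C)C)CC[C@H](C(C)=C)[C@@H](C=C)[C@@H]1C(=O)O[Si](C)(C)C(C)(C)C | intermediate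
18 | silyloxy acid A: C12 OTBS, C4 OSiEt3, C5 CO2H, C1 isopropenyl, C10 vinyl | CC[Si](CC)(CC)O[C@@]1(CO[Si](C)(C)C(C)(C)C)CC[C@H](C(C)=C)[C@@H](C=C)[C@@H]1C(=O)O | intermediate
19 | tert-butyl 2-(bromomethyl)acrylate | C=C(CBr)C(=O)OC(C)(C)C | starting material
20 | triene ester A: 2-(tert-butoxycarbonyl)allyl ester of 18 | CC[Si](CC)(CC)O[C@@]1(CO[Si](C)(C)C(C)(C)C)CC[C@H](C(C)=C)[C@@H](C=C)[C@@H]1C(=O)OCC(=C)C(=O)OC(C)(C)C | intermediate
21 | isopropenyl ε-lactone A: trans-fused seven-membered lactone C5–C6(=O)–O–C7–C8(CO2t-Bu)=C9–C10, C1 isopropenyl, C12 OTBS, C4 OSiEt3 | CC[Si](CC)(CC)O[C@@]1(CO[Si](C)(C)C(C)(C)C)CC[C@H](C(C)=C)[C@H]2C=C(C(=O)OC(C)(C)C)COC(=O)[C@H]12 | intermediate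
22 | protected monomer A: as 21 with C1 isopropyl | CC[Si](CC)(CC)O[C@@]1(CO[Si](C)(C)C(C)(C)C)CC[C@H](C(C)C)[C@H]2C=C(C(=O)OC(C)(C)C)COC(=O)[C@H]12 | intermediate
23 | trimethylsilyl ester A: as 22 with CO2SiMe3 at C8 | CC[Si](CC)(CC)O[C@@]1(CO[Si](C)(C)C(C)(C)C)CC[C@H](C(C)C)[C@H]2C=C(C(=O)O[Si](C)(C)C)COC(=O)[C@H]12 | intermediate
24 | acid partner A: as 22 with CO2H at C8 | CC[Si](CC)(CC)O[C@@]1(CO[Si](C)(C)C(C)(C)C)CC[C@H](C(C)C)[C@H]2C=C(C(=O)O)COC(=O)[C@H]12 | intermediate
25 | adduct B, (1S,2R,3S,4R)-enantiomer of 6 | CC[Si](CC)(CC)O[C@@]12CC[C@@H](C(C)=C1)[C@H](C(OC)OC)[C@H]2C=O | intermediate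
26 | acid B, enantiomer of 7 | CC[Si](CC)(CC)O[C@@]12CC[C@@H](C(C)=C1)[C@H](C(OC)OC)[C@H]2C(=O)O | intermediate
27 | keto aldehyde acid B, enantiomer of 8 | CC[Si](CC)(CC)O[C@]1(C=O)CC[C@@H](C(C)=O)[C@H](C(OC)OC)[C@H]1C(=O)O | intermediate
28 | hydroxy keto acid B, enantiomer of 9 | CC[Si](CC)(CC)O[C@]1(CO)CC[C@@H](C(C)=O)[C@H](C(OC)OC)[C@H]1C(=O)O | intermediate
29 | γ-lactone acetal B, enantiomer of 10 | CC[Si](CC)(CC)O[C@]12CC[C@@H](C(C)=O)[C@H](C(OC)OC)[C@H]1C(=O)OC2 | intermediate
30 | keto aldehyde lactone B, enantiomer of 11 | CC[Si](CC)(CC)O[C@]12CC[C@@H](C(C)=O)[C@H](C=O)[C@H]1C(=O)OC2 | intermediate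
31 | vinyl ketone B, enantiomer of 13 | CC[Si](CC)(CC)O[C@]12CC[C@@H](C(C)=O)[C@H](C=C)[C@H]1C(=O)OC2 | intermediate
32 | diene lactone B, enantiomer of 14 | CC[Si](CC)(CC)O[C@]12CC[C@@H](C(C)=C)[C@H](C=C)[C@H]1C(=O)OC2 | intermediate
33 | potassium hydroxy carboxylate B, enantiomer of 16 | CC[Si](CC)(CC)O[C@]1(CO)CC[C@@H](C(C)=C)[C@H](C=C)[C@H]1C(=O)[O-].[K+] | intermediate
34 | bis-silyl compound B, enantiomer of 17 | CC[Si](CC)(CC)O[C@]1(CO[Si](C)(C)C(C)(C)C)CC[C@@H](C(C)=C)[C@H](C=C)[C@H]1C(=O)O[Si](C)(C)C(C)(C)C | intermediate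
35 | silyloxy acid B, enantiomer of 18 | CC[Si](CC)(CC)O[C@]1(CO[Si](C)(C)C(C)(C)C)CC[C@@H](C(C)=C)[C@H](C=C)[C@H]1C(=O)O | intermediate
36 | triene ester B, enantiomer of 20 | CC[Si](CC)(CC)O[C@]1(CO[Si](C)(C)C(C)(C)C)CC[C@@H](C(C)=C)[C@H](C=C)[C@H]1C(=O)OCC(=C)C(=O)OC(C)(C)C | intermediate
37 | isopropenyl ε-lactone B, enantiomer of 21 | CC[Si](CC)(CC)O[C@]1(CO[Si](C)(C)C(C)(C)C)CC[C@@H](C(C)=C)[C@@H]2C=C(C(=O)OC(C)(C)C)COC(=O)[C@@H]12 | intermediate
38 | protected monomer B, enantiomer of 22 | CC[Si](CC)(CC)O[C@]1(CO[Si](C)(C)C(C)(C)C)CC[C@@H](C(C)C)[C@@H]2C=C(C(=O)OC(C)(C)C)COC(=O)[C@@H]12 | intermediate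
39 | diol partner B: B-series ε-lactone with C4' OH, C12' OH, C1' isopropyl, C8' CO2t-Bu | O[C@]1(CO)CC[C@@H](C(C)C)[C@@H]2C=C(C(=O)OC(C)(C)C)COC(=O)[C@@H]12 | intermediate
40 | mixed anhydride of 24 with 2,4,6-trichlorobenzoic acid | CC[Si](CC)(CC)O[C@@]1(CO[Si](C)(C)C(C)(C)C)CC[C@H](C(C)C)[C@H]2C=C(C(=O)OC(=O)c3c(Cl)cc(Cl)cc3Cl)COC(=O)[C@H]12 | intermediate
41 | protected dimer: C12' ester of 39 with acid 24 (half A: C12 OTBS, C4 OSiEt3; half B: C4' OH, CO2t-Bu) | CC[Si](CC)(CC)O[C@@]1(CO[Si](C)(C)C(C)(C)C)CC[C@H](C(C)C)[C@H]2C=C(C(=O)OC[C@@]3(O)CC[C@@H](C(C)C)[C@@H]4C=C(C(=O)OC(C)(C)C)COC(=O)[C@@H]34)COC(=O)[C@H]12 | intermediate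
42 | persilylated acid: as 41 with CO2SiMe3 in place of CO2t-Bu and C4' OSiMe3 | CC[Si](CC)(CC)O[C@@]1(CO[Si](C)(C)C(C)(C)C)CC[C@H](C(C)C)[C@H]2C=C(C(=O)OC[C@@]3(O[Si](C)(C)C)CC[C@@H](C(C)C)[C@@H]4C=C(C(=O)O[Si](C)(C)C)COC(=O)[C@@H]34)COC(=O)[C@H]12 | intermediate
43 | CNP0340505.1 | CC(C)[C@H]1CC[C@@](O)(CO)[C@H]2C(=O)OCC(C(=O)OC[C@@]3(O)CC[C@@H](C(C)C)[C@@H]4C=C(C(=O)O)COC(=O)[C@H]43)=C[C@H]12 | target

**Step count and risks**

Total step count: 23. Longest linear sequence: 13 steps (step 1, steps 2–11 or 12–21, steps 22 and 23).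

Steps most likely to fail:

1. Step 2 (the same holds for its mirror image, step 12). The ammonium salt and water may protodesilylate the dienol ether before cycloaddition. Conjugate addition may also occur without ring closure, followed by loss of the silyl group, and endo or facial selectivity may be eroded. Fallback: setting out from 4 and 5, an uncatalysed thermal Diels–Alder reaction (toluene, 90 °C, BHT) should give the racemic endo adduct F1. Pinnick oxidation as in step 3 would give the racemic acid F2. Classical resolution with (R)-1-phenylethylamine would separate the (R)-1-phenylethylammonium salt of acid 7 F3 from the (R)-1-phenylethylammonium salt of acid 26 F4, one by crystallisation and the other from the mother liquor (which is which would have to be established). Acidification returns the route at 7 (A series) and at 26 (B series), so one cycloaddition serves both halves.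

2. Step 9 (and its mirror image, step 19). Ring closure onto the electron-poor 1,1-disubstituted acrylate may be slow, so that intermolecular metathesis at the vinyl group and catalyst decay take over. Fallback for step 9: setting out from 18, esterification with excess 2-methylenepropane-1,3-diol (EDC·HCl, DMAP, CH2Cl2) would give the hydroxy allyl ester A F5. Its electron-neutral, hydroxyl-bearing alkene should close more readily with RuCl2(H2IMes)(PCy3)(=CHPh) to the allylic alcohol lactone A F6. Oxidation with MnO2 would give the enal lactone A F7, and Pinnick oxidation the isopropenyl acid A F8. Hydrogenation with H2/RhCl(PPh3)3 brings the route back at 24. Fallback for step 19: setting out from 35, the same sequence would give the hydroxy allyl ester B F9, the allylic alcohol lactone B F10, the enal lactone B F11 and the isopropenyl acid B F12. Esterification of F12 with tert-butyl 2,2,2-trichloroacetimidate brings the route back at 37.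

3. Step 22. Acylation of the neopentyl C12' hydroxyl may be slow, and DMAP may add in conjugate fashion to the activated acrylate and open the lactone of half A. Fallback: the union is made by carboxylate alkylation instead, setting out from 39 and 18. Diol 39 would be acylated at the primary hydroxyl with 2-(bromomethyl)acrylic acid (DCC, DMAP (cat.), CH2Cl2, 0 °C) to the bromomethylacrylate of B F13. The caesium salt of 18 (Cs2CO3, DMF) would be alkylated by F13 to the linked triene diester F14. Ring-closing metathesis as in step 9 would close the lactone of half A to the isopropenyl dimer F15. Hydrogenation with H2/RhCl(PPh3)3 brings the route back at 41.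

**Further compounds**

F1 | step 2 | racemic endo adduct (1:1 mixture of 6 and 25) | CC[Si](CC)(CC)O[C@]12CC[C@H](C(C)=C1)[C@@H](C(OC)OC)[C@@H]2C=O.CC[Si](CC)(CC)O[C@@]12CC[C@@H](C(C)=C1)[C@H](C(OC)OC)[C@H]2C=O
F2 | step 2 | racemic acid (1:1 mixture of 7 and 26) | CC[Si](CC)(CC)O[C@]12CC[C@H](C(C)=C1)[C@@H](C(OC)OC)[C@@H]2C(=O)O.CC[Si](CC)(CC)O[C@@]12CC[C@@H](C(C)=C1)[C@H](C(OC)OC)[C@H]2C(=O)O
F3 | step 2 | (R)-1-phenylethylammonium salt of acid 7 | CC[Si](CC)(CC)O[C@]12CC[C@H](C(C)=C1)[C@@H](C(OC)OC)[C@@H]2C(=O)[O-].C[C@@H]([NH3+])c1ccccc1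
F4 | step 2 | (R)-1-phenylethylammonium salt of acid 26 | CC[Si](CC)(CC)O[C@@]12CC[C@@H](C(C)=C1)[C@H](C(OC)OC)[C@H]2C(=O)[O-].C[C@@H]([NH3+])c1ccccc1
F5 | step 9 | hydroxy allyl ester A (2-(hydroxymethyl)allyl ester of 18) | CC[Si](CC)(CC)O[C@@]1(CO[Si](C)(C)C(C)(C)C)CC[C@H](C(C)=C)[C@@H](C=C)[C@@H]1C(=O)OCC(=C)CO
F6 | step 9 | allylic alcohol lactone A (as 21 with CH2OH at C8) | CC[Si](CC)(CC)O[C@@]1(CO[Si](C)(C)C(C)(C)C)CC[C@H](C(C)=C)[C@H]2C=C(CO)COC(=O)[C@H]12
F7 | step 9 | enal lactone A (as 21 with CHO at C8) | CC[Si](CC)(CC)O[C@@]1(CO[Si](C)(C)C(C)(C)C)CC[C@H](C(C)=C)[C@H]2C=C(C=O)COC(=O)[C@H]12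
F8 | step 9 | isopropenyl acid A (as 21 with CO2H at C8) | CC[Si](CC)(CC)O[C@@]1(CO[Si](C)(C)C(C)(C)C)CC[C@H](C(C)=C)[C@H]2C=C(C(=O)O)COC(=O)[C@H]12
F9 | step 19 | hydroxy allyl ester B (enantiomer of F5) | CC[Si](CC)(CC)O[C@]1(CO[Si](C)(C)C(C)(C)C)CC[C@@H](C(C)=C)[C@H](C=C)[C@H]1C(=O)OCC(=C)CO
F10 | step 19 | allylic alcohol lactone B (enantiomer of F6) | CC[Si](CC)(CC)O[C@]1(CO[Si](C)(C)C(C)(C)C)CC[C@@H](C(C)=C)[C@@H]2C=C(CO)COC(=O)[C@@H]12
F11 | step 19 | enal lactone B (enantiomer of F7) | CC[Si](CC)(CC)O[C@]1(CO[Si](C)(C)C(C)(C)C)CC[C@@H](C(C)=C)[C@@H]2C=C(C=O)COC(=O)[C@@H]12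
F12 | step 19 | isopropenyl acid B (enantiomer of F8) | CC[Si](CC)(CC)O[C@]1(CO[Si](C)(C)C(C)(C)C)CC[C@@H](C(C)=C)[C@@H]2C=C(C(=O)O)COC(=O)[C@@H]12
F13 | step 22 | bromomethylacrylate of B (C12' 2-(bromomethyl)acrylate of 39) | C=C(CBr)C(=O)OC[C@@]1(O)CC[C@@H](C(C)C)[C@@H]2C=C(C(=O)OC(C)(C)C)COC(=O)[C@@H]12
F14 | step 22 | linked triene diester (C6 carboxylate of 18 alkylated by F13) | CC[Si](CC)(CC)O[C@@]1(CO[Si](C)(C)C(C)(C)C)CC[C@H](C(C)=C)[C@@H](C=C)[C@@H]1C(=O)OCC(=C)C(=O)OC[C@@]2(O)CC[C@@H](C(C)C)[C@@H]3C=C(C(=O)OC(C)(C)C)COC(=O)[C@@H]23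
F15 | step 22 | isopropenyl dimer (as 41 with isopropenyl at C1 of half A) | CC[Si](CC)(CC)O[C@@]1(CO[Si](C)(C)C(C)(C)C)CC[C@H](C(C)=C)[C@H]2C=C(C(=O)OC[C@@]3(O)CC[C@@H](C(C)C)[C@@H]4C=C(C(=O)OC(C)(C)C)COC(=O)[C@@H]34)COC(=O)[C@H]12
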